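The easy part of this handover is the count. Both flasks hold less substrate than partner, so substrate is the limiting reagent, and we follow its balance as it leaves: with partner, giving intermediate and released group; with released group, giving side product B; or with intermediate, giving side product A. Intermediate meanwhile exchanges with target and with the isomer of the product.

the same everywhere: substrate 0.0020 M; partner 1.20 equiv; time 20 s

| charge | temperature |
|---|---|
| Friday's | 35 °C |
| Thursday's | 65 °C |

- the flask that comes out highest in amount of intermediate, in percent of the substrate charged, or "all alike" when all lie within 1.5 percentage points (Friday's / Thursday's / all alike)
- intermediate at the end, in percent of the substrate charged, Friday's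
- intermediate at the end, in percent of the substrate charged, Thursday's

- percent here means substrate units held: one side product A counts as two
- the list of constants is for 35 °C, to be carried to other temperatures by the activation energies and enthalpies

    substrate + partner → intermediate + released group (k1 = 21.6 /M/s, Ea1 = 46.0 kJ/mol)
    intermediate ⇌ target (K2 = 1.10, k2 = 0.537 /s, Ea2 = 71.0 kJ/mol, ΔH2 = −37.0 kJ/mol)
    intermediate ⇌ isomer of the product (K3 = 2.52, k3 = 0.177 /s, Ea3 = 72.0 kJ/mol, ΔH3 = −15.0 kJ/mol)
    substrate + intermediate → side product A (k4 = 2.98 /M/s, Ea4 = 49.0 kJ/mol)
    target → over-reaction product (k5 = 8.88 × 10⁻⁵ /s, Ea5 = 91.0 kJ/mol)
    substrate + released group → side product B (k6 = 14.0 /M/s, Ea6 = 38.0 kJ/mol)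
    (constants at 35 °C)

At Thursday's temperature the rate constant of substrate with partner is 2.04 times that with released group, and this ratio, the split, times partner over released group gives the rate of the first way over the second.

Leaving side product A aside, we integrate that balance for Thursday's and try partner down to a third of its charge. By then 80.0% of the substrate charge has passed through the partner, released group stands at 58.9%, and side product B holds 21.1%, so the sum of 101% accounts for the charge.

The exchanges on Thursday's relax quickly, in 0.0258 s for target and 0.194 s for the isomer, so intermediate keeps its equilibrium share of 35.7%. That gives us 28.5% on Thursday's, an upper figure with side product A left out.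

On Friday's the substrate half-life against the charged partner is 13.4 s, not short against 20 s, so you will find substrate still there. Roughly 64.5% is consumed, and an equilibrium share of 21.6% gives us 14.0%.

At our balance point on Thursday's the first way still runs 1.38 times the second.

The forecast names Thursday's, with 13.5% for Friday's and 26.2% for Thursday's, since “the exothermic equilibria shift back”, and its Thursday's figure lies below ours. The simulation gives 13.6% on Friday's and 26.2% on Thursday's, so Thursday's comes out higher, and our Thursday's upper figure stands 2.3 percentage points above it.

At the end of Thursday's, substrate goes 1.5 times as fast with partner as with released group, and the split times the partner and released group standing there gives 1.54. In the neighbour of Thursday's charged with 0.480 equiv of partner, the same product at the end is 0.472, so released group has overtaken partner there, with side product B at 22.0% and intermediate at 14.1%.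

Its constants are assumed.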